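The route disconnects the C3–C4 bond of the cyclopentane back to a six-membered ring: quaternary C4, which carries a methyl group and the one-carbon branch C9′, is the signature of a contracted 1-methylcyclohexene oxide. In one operation the key step breaks the C3–C9′ bond, forms C3–C4, closes the five-membered ring of the hydroazulene, sets the C4 stereocentre and releases C9′ as a formyl group for attachment of the phloroglucinol unit. Its precursor is the β-epoxide (C4–C9′) of a trans-fused cyclohexene–cycloheptane that already holds the C7 isopropenyl group and the silyl-protected C10 carbinol.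

Key step: step 13

Remark on numbering: atoms carry the numbers of the target (seven-membered ring C1, C5–C10; C2–C4 complete the five-membered ring; C9′ is the benzylic carbon and is a ring atom between C3 and C4 in the six–seven bicycle); β is the face of the C7 isopropenyl group.
Remark on stereocontrol: organocopper additions to 5-substituted cyclohept-2-enones tend to place the new group cis to the 5-substituent, and methyl organometallics tend to enter a ring ketone equatorially; both are the wrong sense here, so C5 is set by a ligand-controlled rhodium addition and C10 by an aluminium-directed axial methyl addition.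
Remark on C9′: compounds 22–24 are carried as mixtures of C9′ epimers, which converge in quinone methide 25.

Step 1
Reactants: 1 (R)-limonene
Product: 2 (5R)-7,7-dimethoxy-5-(prop-1-en-2-yl)heptan-2-one
Conditions: O3 (1 equiv), CH2Cl2/MeOH, −78 °C; p-TsOH (cat.), −78 °C to rt; NaHCO3, Me2S
Reagents that add atoms: ozone [O-][O+]=O; methanol CO
Why: Criegee ozonolysis should cleave the electron-rich trisubstituted ring alkene in preference to the isopropenyl group, the free aldehyde terminus being acetalised under acid before the sulfide releases the methyl ketone; the stereocentre is untouched.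

Step 2
Reactants: 2 (5R)-7,7-dimethoxy-5-(prop-1-en-2-yl)heptan-2-one
Product: 4 diethyl [(5R)-7,7-dimethoxy-2-oxo-5-(prop-1-en-2-yl)heptyl]phosphonate, via keto phosphonite 3 (not isolated)
Conditions: LiN(iPr)2, THF, −78 °C; ClP(OEt)2, −78 °C to rt; air (O2), rt
Reagents that add atoms: diethyl chlorophosphite CCOP(Cl)OCC; dioxygen O=O
Why: Kinetic deprotonation should occur at the methyl group, the enolate is C-phosphinylated by the soft chlorophosphite and the phosphonite is oxidised by air to the β-keto phosphonate (enolate phosphinylation–oxidation).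

Step 3
Reactants: 4 diethyl [(5R)-7,7-dimethoxy-2-oxo-5-(prop-1-en-2-yl)heptyl]phosphonate
Product: 5 diethyl [(5R)-2,7-dioxo-5-(prop-1-en-2-yl)heptyl]phosphonate
Conditions: Amberlyst-15 (H+ resin, cat.), acetone/H2O, rt
Reagents that add atoms: water O
Why: Acid-catalysed acetal hydrolysis should free the aldehyde under conditions too mild to hydrate or shift the isopropenyl alkene.

Step 4
Reactants: 5 diethyl [(5R)-2,7-dioxo-5-(prop-1-en-2-yl)heptyl]phosphonate
Product: 6 (5R)-5-(prop-1-en-2-yl)cyclohept-2-en-1-one
Conditions: K2CO3, 18-crown-6, toluene, 70 °C, high dilution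
Reagents that add atoms: none
Why: Intramolecular Horner–Wadsworth–Emmons olefination: the weak base forms only the phosphonate-stabilised carbanion, which condenses with the aldehyde to close the seven-membered enone, dilution suppressing oligomers.

Step 5
Reactants: 6 (5R)-5-(prop-1-en-2-yl)cyclohept-2-en-1-one
Product: 8 (4S)-4-(prop-1-en-2-yl)cyclohepta-2,6-dien-1-one, via silyl dienol ether 7 (not isolated)
Conditions: LiN(iPr)2, Me3SiCl, THF, −78 °C; then Pd(OAc)2 (1 equiv), MeCN, rt
Reagents that add atoms: none
Why: Saegusa–Ito oxidation: kinetic α′ deprotonation (C9) gives the 2-silyloxy diene and palladium diacetate introduces the C8=C9 bond, so that C1 becomes the α′ position of an enone for the later regiodefined alkylation.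

Step 6
Reactants: 8 (4S)-4-(prop-1-en-2-yl)cyclohepta-2,6-dien-1-one; 9 isopropenylboronic acid pinacol ester
Product: 10 (4S,6S)-4,6-di(prop-1-en-2-yl)cyclohept-2-en-1-one
Conditions: [Rh(OH)((S)-BINAP)]2 (3 mol%), dioxane/H2O, 40 °C
Reagents that add atoms: none
Why: Hayashi–Miyaura rhodium-catalysed 1,4-addition should occur at the unhindered terminus C5 (C8 is flanked by branched C7), and (S)-BINAP, which gives (S)-3-substituted cycloheptanones from cyclohept-2-enone, should deliver isopropenyl to the α face, trans to the C7 group, by ligand control.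

Step 7
Reactants: 10 (4S,6S)-4,6-di(prop-1-en-2-yl)cyclohept-2-en-1-one; 11 4-iodobut-1-ene
Product: 12 (4S,6S,7R)-7-(but-3-en-1-yl)-4,6-di(prop-1-en-2-yl)cyclohept-2-en-1-one
Conditions: LiN(iPr)2, THF, −78 °C; 11, DMPU, −78 to −30 °C
Reagents that add atoms: none
Why: Kinetic deprotonation of the enone gives the cross-conjugated α′ enolate at C1 only, and the primary iodide should enter anti to the adjacent C5 isopropenyl group, setting the C1/C5 trans relationship (α′-alkylation of an enone).

Step 8
Reactants: 12 (4S,6S,7R)-7-(but-3-en-1-yl)-4,6-di(prop-1-en-2-yl)cyclohept-2-en-1-one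
Product: 13 (2R,3S,5R)-2-(but-3-en-1-yl)-3,5-di(prop-1-en-2-yl)cycloheptan-1-one
Conditions: [(Ph3P)CuH]6 (0.4 equiv), toluene, H2O (2 equiv), rt
Reagents that add atoms: none
Why: Copper hydride conjugate reduction is specific for the enone C8=C9 bond and should leave the three isolated alkenes, while C1 stays in the more stable trans arrangement.

Step 9
Reactants: 13 (2R,3S,5R)-2-(but-3-en-1-yl)-3,5-di(prop-1-en-2-yl)cycloheptan-1-one
Product: 14 trans-fused cyclohexeno-cycloheptanone (C10 ketone; C4=C9′ alkene; H1 α; H5 β; 7β-isopropenyl)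
Conditions: second-generation Grubbs catalyst RuCl2(=CHPh)(PCy3)(H2IMes) (5 mol%), CH2Cl2, 40 °C
Reagents that add atoms: none
Why: Ring-closing metathesis between the terminal butenyl alkene and the C5 isopropenyl group should give the trisubstituted cyclohexene with loss of ethene, the trans-diequatorial branches closing the trans-fused ring and the C7 isopropenyl group having no partner within reach.

Step 10
Reactants: 14 trans-fused cyclohexeno-cycloheptanone
Product: 15 tertiary alcohol (10β-methyl; 10α-hydroxy)
Conditions: MeAl(OAr)2 (Ar = 2,6-di-tert-butyl-4-methylphenyl; MAD, 3 equiv), toluene, −78 °C; MeLi, −78 °C; H2O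
Reagents that add atoms: methyllithium [Li]C
Why: Amphiphilic carbonyl alkylation: the bulky aluminium aryloxide should complex the ketone on its open equatorial (α) side so that methyllithium attacks axially from the β face, anti to axial H1, giving 10β-methyl and 10α-hydroxyl, the reverse of uncomplexed methyllithium.

Step 11
Reactants: 15 tertiary alcohol (10β-methyl; 10α-hydroxy)
Product: 16 triethylsilyl ether of 15
Conditions: Et3SiOTf, 2,6-lutidine, CH2Cl2, 0 °C
Reagents that add atoms: triethylsilyl trifluoromethanesulfonate CC[Si](CC)(CC)OS(=O)(=O)C(F)(F)F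
Why: Silyl triflate with a hindered base silylates the tertiary alcohol, giving a spectator group that should survive the aluminium Lewis acid and the aryllithium.

Step 12
Reactants: 16 triethylsilyl ether of 15
Product: 17 β-epoxide of the bicyclo[5.4.0]undecene (C4–C9′ epoxide; oxygen β; C4 methyl α)
Conditions: L-fructose-derived Shi ketone (30 mol%), Oxone (KHSO5), K2CO3, Bu4NHSO4 (cat.), MeCN/CH2(OMe)2/aq. Na2B4O7 buffer, 0 °C
Reagents that add atoms: potassium peroxymonosulfate [K+].[O-]S(=O)(=O)OO
Why: Shi epoxidation: the chiral dioxirane should oxidise the trisubstituted C4=C9′ alkene much faster than the 1,1-disubstituted isopropenyl group, and the spiro transition state of this catalyst enantiomer delivers oxygen to the β face by reagent control, the intrinsic bias of the half-chair (one pseudo-axial allylic hydrogen on each face) being small.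

Step 13
Reactants: 17 β-epoxide of the bicyclo[5.4.0]undecene
Product: 18 C4-formyl hydroazulene (4α-methyl; 4β-formyl; H1 α; H5 β; 7β-isopropenyl; 10α-triethylsilyloxy)
Conditions: MeAl(OAr′)2 (Ar′ = 4-bromo-2,6-di-tert-butylphenyl; MABR, 20 mol%), CH2Cl2, −78 to −40 °C
Reagents that add atoms: none
Why: The aluminium Lewis acid binds the epoxide oxygen, the C4–O bond ionises at the tertiary centre and the C9′–C3 ring bond shifts to C4 while C9′ becomes the carbonyl carbon (Meinwald rearrangement, a semipinacol 1,2-shift). The closest known reaction type is the contraction of 1-methylcyclohexene oxides to 1-methylcyclopentanecarbaldehydes by methylaluminium bis(aryloxides). The cyclopentane closes by 1,2-alkyl migration, that is by ring contraction of the cyclohexane forming C3–C4, not by a new cyclisation. C4 is set with inversion: C3 enters on the α face, anti to the departing β oxygen, and the trans ring fusion holds C3 on that face, so the formyl group ends β and the methyl α. Ring-bond migration must beat hydride shift to the C9′ ketone; in the β-epoxide the C9′–O bond becomes axial once C4–O breaks, which leaves C9′–H equatorial and badly aligned with the empty orbital at C4, and the bulky aryloxide ligands disfavour the hydride-shift geometry further, while the C10 silyl ether is anti to C4 across C1–C5 and cannot take part.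

Step 14
Reactants: 19 3,5-dimethoxyphenol
Product: 20 1,3-dimethoxy-5-{[2-(trimethylsilyl)ethoxy]methoxy}benzene
Conditions: NaH, DMF, 0 °C; Me3SiCH2CH2OCH2Cl, rt
Reagents that add atoms: 2-(trimethylsilyl)ethoxymethyl chloride C[Si](C)(C)CCOCCl
Why: Williamson-type O-alkylation of the phenoxide installs a fluoride-labile acetal that also directs ortho-lithiation.

Step 15
Reactants: 18 C4-formyl hydroazulene; 20 1,3-dimethoxy-5-{[2-(trimethylsilyl)ethoxy]methoxy}benzene
Product: 22 aryl carbinol (C9′ epimers), via aryllithium 21 (not isolated)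
Conditions: 20, n-BuLi, THF, 0 °C; then 18, −78 to 0 °C; H2O
Reagents that add atoms: none
Why: Directed ortho-metalation between the acetal oxygen and a methoxy group gives the aryllithium, which should add to the non-enolisable neopentyl aldehyde (1,2-addition); the C9′ configuration is immaterial because both epimers converge later.

Step 16
Reactants: 22 aryl carbinol (C9′ epimers)
Product: 23 triol (free phenol; C9′ and C10 hydroxyls)
Conditions: Bu4NF (excess), THF/DMPU, 60 °C
Reagents that add atoms: none
Why: Fluoride should cleave the aryl SEM ether (fragmentation to ethene and formaldehyde) and the tertiary silyl ether in one operation, without acid that would ionise the electron-rich benzylic alcohol.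

Step 17
Reactants: 23 triol
Product: 24 aryl tert-butyl carbonate of 23
Conditions: Boc2O, DMAP (cat.), CH2Cl2, 0 °C
Reagents that add atoms: di-tert-butyl dicarbonate CC(C)(C)OC(=O)OC(=O)OC(C)(C)C
Why: Under DMAP catalysis the phenol is acylated far faster than the hindered secondary benzylic and the tertiary alcohols (chemoselective carbonate formation).

Step 18
Reactants: 24 aryl tert-butyl carbonate of 23
Product: 26 (9′R)-isobutyl phenol, via o-quinone methide 25 (not isolated)
Conditions: i-BuMgBr (5 equiv), THF, −78 °C to rt; H2O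
Reagents that add atoms: isobutylmagnesium bromide CC(C)C[Mg]Br
Why: o-Quinone methide formation and 1,4-addition: the benzylic magnesium alkoxide takes over the carbonate group, the phenoxide expels tert-butyl carbonate, and the Grignard reagent adds to C9′ with rearomatisation, 1,3-allylic strain holding the C4 methyl in the quinone methide plane so that isobutyl should enter anti to ring-fusion carbon C5, which is the required C9′ configuration.

Step 19
Reactants: 26 (9′R)-isobutyl phenol
Product: 27 2,4,6-trimethoxyphenyl compound
Conditions: MeI, K2CO3, acetone, 50 °C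
Reagents that add atoms: iodomethane CI
Why: Williamson methylation of the phenol (the tertiary alcohol does not react) gives three like methyl ethers for the metalation chemistry.

Step 20
Reactants: 27 2,4,6-trimethoxyphenyl compound
Product: 28 3′,5′-dibromo compound
Conditions: NBS (2 equiv), MeCN, −20 °C, dark
Reagents that add atoms: N-bromosuccinimide O=C1CCC(=O)N1Br
Why: Electrophilic aromatic bromination of the two remaining ring positions, each flanked by two methoxy groups, should be far faster than any reaction of the reagent at the alkenes.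

Step 21
Reactants: 28 3′,5′-dibromo compound
Product: 29 tri-O-methyl dialdehyde
Conditions: t-BuLi (5 equiv), THF, −78 °C; DMF, −78 to 0 °C; H2O
Reagents that add atoms: N,N-dimethylformamide CN(C)C=O
Why: After deprotonation of the alcohol, double bromine–lithium exchange (each carbon is stabilised by two ortho methoxy groups) and formylation with DMF should install both formyl groups under basic conditions.

Step 22
Reactants: 29 tri-O-methyl dialdehyde
Product: 30 target CNP0594576.1
Conditions: 4-MeC6H4SLi (excess), HMPA/toluene, 120 °C; then 1 M HCl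
Reagents that add atoms: none
Why: Thiolate demethylation (SN2 at methyl) should cleave the three aryl methyl ethers, each activated by an ortho formyl group, under basic conditions that spare the tertiary alcohol and the isopropenyl group.

Compound list
1 | (R)-limonene | CC1=CC[C@@H](CC1)C(C)=C | starting material
2 | (5R)-7,7-dimethoxy-5-(prop-1-en-2-yl)heptan-2-one | CC(=O)CC[C@H](CC(OC)OC)C(C)=C | intermediate
3 | diethyl [(5R)-7,7-dimethoxy-2-oxo-5-(prop-1-en-2-yl)heptyl]phosphonite | CCOP(OCC)CC(=O)CC[C@H](CC(OC)OC)C(C)=C | intermediate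
4 | diethyl [(5R)-7,7-dimethoxy-2-oxo-5-(prop-1-en-2-yl)heptyl]phosphonate | CCOP(=O)(OCC)CC(=O)CC[C@H](CC(OC)OC)C(C)=C | intermediate
5 | diethyl [(5R)-2,7-dioxo-5-(prop-1-en-2-yl)heptyl]phosphonate | CCOP(=O)(OCC)CC(=O)CC[C@H](CC=O)C(C)=C | intermediate
6 | (5R)-5-(prop-1-en-2-yl)cyclohept-2-en-1-one | C=C(C)[C@@H]1CCC(=O)C=CC1 | intermediate
7 | trimethyl{[(6S)-6-(prop-1-en-2-yl)cyclohepta-1,3-dien-2-yl]oxy}silane | C=C(C)[C@@H]1CC=C(O[Si](C)(C)C)C=CC1 | intermediate
8 | (4S)-4-(prop-1-en-2-yl)cyclohepta-2,6-dien-1-one | C=C(C)[C@@H]1C=CC(=O)C=CC1 | intermediate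
9 | isopropenylboronic acid pinacol ester | CC(=C)B1OC(C)(C)C(C)(C)O1 | starting material
10 | (4S,6S)-4,6-di(prop-1-en-2-yl)cyclohept-2-en-1-one | C=C(C)[C@@H]1C=CC(=O)C[C@H](C1)C(C)=C | intermediate
11 | 4-iodobut-1-ene | C=CCCI | starting material
12 | (4S,6S,7R)-7-(but-3-en-1-yl)-4,6-di(prop-1-en-2-yl)cyclohept-2-en-1-one | C=C(C)[C@@H]1C=CC(=O)[C@H](CCC=C)[C@H](C1)C(C)=C | intermediate
13 | (2R,3S,5R)-2-(but-3-en-1-yl)-3,5-di(prop-1-en-2-yl)cycloheptan-1-one | C=C(C)[C@@H]1CCC(=O)[C@H](CCC=C)[C@H](C1)C(C)=C | intermediate
14 | trans-fused cyclohexeno-cycloheptanone: C10 ketone; C4=C9′ alkene bearing the C4 methyl; H1 α; H5 β; 7β-isopropenyl | C=C(C)[C@@H]1CCC(=O)[C@@H]2CCC=C(C)[C@H]2C1 | intermediate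
15 | tertiary alcohol from 14: 10β-methyl; 10α-hydroxy | C=C(C)[C@@H]1CC[C@@](C)(O)[C@@H]2CCC=C(C)[C@H]2C1 | intermediate
16 | triethylsilyl ether of 15 | C=C(C)[C@@H]1CC[C@@](C)(O[Si](CC)(CC)CC)[C@@H]2CCC=C(C)[C@H]2C1 | intermediate
17 | 4β,9′β-epoxide of 16 (epoxide oxygen β; C4 methyl α) | C=C(C)[C@@H]1CC[C@@](C)(O[Si](CC)(CC)CC)[C@@H]2CC[C@@H]3O[C@]3(C)[C@H]2C1 | intermediate
18 | trans-fused hydroazulene aldehyde: 4α-methyl; 4β-formyl; H1 α; H5 β; 7β-isopropenyl; 10β-methyl; 10α-triethylsilyloxy | C=C(C)[C@@H]1CC[C@@](C)(O[Si](CC)(CC)CC)[C@@H]2CC[C@](C)(C=O)[C@H]2C1 | intermediate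
19 | 3,5-dimethoxyphenol | COc1cc(O)cc(OC)c1 | starting material
20 | 1,3-dimethoxy-5-{[2-(trimethylsilyl)ethoxy]methoxy}benzene | COc1cc(OC)cc(OCOCC[Si](C)(C)C)c1 | intermediate
21 | 2,4-dimethoxy-6-{[2-(trimethylsilyl)ethoxy]methoxy}phenyllithium | [Li]c1c(OC)cc(OC)cc1OCOCC[Si](C)(C)C | intermediate
22 | aryl carbinol: formyl carbon of 18 converted into CH(OH)Ar; Ar = 2,4-dimethoxy-6-(SEM-oxy)phenyl; both C9′ epimers | C=C(C)[C@@H]1CC[C@@](C)(O[Si](CC)(CC)CC)[C@@H]2CC[C@](C)(C(O)c3c(OC)cc(OC)cc3OCOCC[Si](C)(C)C)[C@H]2C1 | intermediate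
23 | triol: 22 without the SEM and triethylsilyl groups (2-hydroxy-4,6-dimethoxyphenyl carbinol; free 10α-hydroxyl) | C=C(C)[C@@H]1CC[C@@](C)(O)[C@@H]2CC[C@](C)(C(O)c3c(O)cc(OC)cc3OC)[C@H]2C1 | intermediate
24 | aryl tert-butyl carbonate of 23 (phenol oxygen acylated) | C=C(C)[C@@H]1CC[C@@](C)(O)[C@@H]2CC[C@](C)(C(O)c3c(OC(=O)OC(C)(C)C)cc(OC)cc3OC)[C@H]2C1 | intermediate
25 | o-quinone methide: C9′ doubly bonded to C6 of a 3,5-dimethoxycyclohexa-2,4-dien-1-one | C=C(C)[C@@H]1CC[C@@](C)(O)[C@@H]2CC[C@](C)(C=C3C(=O)C=C(OC)C=C3OC)[C@H]2C1 | intermediate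
26 | (9′R)-phenol: C9′ bears H; isobutyl; 2-hydroxy-4,6-dimethoxyphenyl; C4 of the hydroazulene | C=C(C)[C@@H]1CC[C@@](C)(O)[C@@H]2CC[C@](C)([C@@H](CC(C)C)c3c(O)cc(OC)cc3OC)[C@H]2C1 | intermediate
27 | methyl ether of 26 (2,4,6-trimethoxyphenyl) | C=C(C)[C@@H]1CC[C@@](C)(O)[C@@H]2CC[C@](C)([C@@H](CC(C)C)c3c(OC)cc(OC)cc3OC)[C@H]2C1 | intermediate
28 | 3′,5′-dibromo derivative of 27 | C=C(C)[C@@H]1CC[C@@](C)(O)[C@@H]2CC[C@](C)([C@@H](CC(C)C)c3c(OC)c(Br)c(OC)c(Br)c3OC)[C@H]2C1 | intermediate
29 | 3′,5′-diformyl-2′,4′,6′-trimethoxyphenyl compound | C=C(C)[C@@H]1CC[C@@](C)(O)[C@@H]2CC[C@](C)([C@@H](CC(C)C)c3c(OC)c(C=O)c(OC)c(C=O)c3OC)[C@H]2C1 | intermediate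
30 | CNP0594576.1: 3′,5′-diformyl-2′,4′,6′-trihydroxyphenyl compound; (9′R); 4α-methyl; H1 α; H5 β; 7β-isopropenyl; 10β-methyl; 10α-hydroxy | C=C(C)[C@@H]1CC[C@@](C)(O)[C@@H]2CC[C@](C)([C@@H](CC(C)C)c3c(O)c(C=O)c(O)c(C=O)c3O)[C@H]2C1 | target

Total step count: 22. Longest linear sequence: 21 steps (steps 1–13, then 15–22; step 14 prepares the aryl partner).

Steps most likely to fail

Step 6. The cross-conjugated dienone may suffer double addition or addition at the hindered C8 terminus, and its γ-hydrogen at C7 may be lost under the aqueous rhodium conditions, with double-bond migration and erosion of the C7 configuration. The fallback avoids the dienone and sets out from enone 6. The same (S)-BINAP rhodium addition of 9 to the simple enone should give (3S,5R)-3,5-di(prop-1-en-2-yl)cycloheptan-1-one F1. Formylation under equilibrating conditions (HCO2Et, NaH) at the less hindered C9 gives the hydroxymethylene ketone F2, and n-BuSH with p-TsOH converts it into the n-butylthiomethylene-blocked ketone F3. With C9 blocked, t-BuOK and 11 can alkylate only C1, anti to the C5 isopropenyl group, giving the blocked butenyl ketone F4. Aqueous KOH removes the blocking group and the route is rejoined at ketone 13.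

Step 12. Facial selectivity may be poor if the chiral dioxirane and the substrate are mismatched, and some oxidation of the isopropenyl group may compete. The fallback gives up reagent control and sets out from 16. Buffered mCPBA (NaHCO3, CH2Cl2, 0 °C) epoxidises the trisubstituted alkene on both faces; the β-epoxide 17 is separated by chromatography and carried on. The α-epoxide F5, which is the wrong isomer for the contraction because its C9′–H would become axial and shift, is returned to alkene 16 by deoxygenation with PPh3 and CH3ReO3 (cat.) and recycled.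

Step 13. Under the oxophilic aluminium reagent, cleavage of the tertiary silyl ether or proton loss from the C4 cation to allylic alcohols may outrun the 1,2-shift. The fallback generates the same cation in two stages from 17. MgBr2·OEt2 (Et2O, −20 °C) opens the epoxide at C4 in the trans-diaxial sense to give the bromohydrin F6 (4α-bromo, 9′β-hydroxy). AgBF4 with 2,6-di-tert-butylpyridine then ionises the tertiary C–Br bond, and the C9′–C3 bond, held on the α face by the trans ring fusion, migrates to give aldehyde 18 (halohydrin semipinacol rearrangement).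

Further compounds
F1 | step 6 | (3S,5R)-3,5-di(prop-1-en-2-yl)cycloheptan-1-one | C=C(C)[C@@H]1CCC(=O)C[C@H](C1)C(C)=C
F2 | step 6 | 7-(hydroxymethylene) derivative of F1 (at C9, target numbering) | C=C(C)[C@@H]1CC(=CO)C(=O)C[C@H](C1)C(C)=C
F3 | step 6 | 7-[(butylsulfanyl)methylene] derivative of F1 | C=C(C)[C@@H]1CC(=CSCCCC)C(=O)C[C@H](C1)C(C)=C
F4 | step 6 | 2-(but-3-en-1-yl) derivative of F3 (butenyl β at C1, trans to the C5 isopropenyl) | C=C(C)[C@@H]1CC(=CSCCCC)C(=O)[C@H](CCC=C)[C@H](C1)C(C)=C
F5 | step 12 | 4α,9′α-epoxide of 16 | C=C(C)[C@@H]1CC[C@@](C)(O[Si](CC)(CC)CC)[C@@H]2CC[C@H]3O[C@@]3(C)[C@H]2C1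
F6 | step 13 | bromohydrin from 17: 4α-bromo; 4β-methyl; 9′β-hydroxy | C=C(C)[C@@H]1CC[C@@](C)(O[Si](CC)(CC)CC)[C@@H]2CC[C@H](O)[C@@](C)(Br)[C@H]2C1
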